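The ratio of the violet flask's shortfall s (the percent of charged substrate not yet product) at 0.833 h to that at 3.00 h is 1.24, and two chemists dispute what that ratio means for the flask to be judged now, since the violet run is this very flask, followed so far.

| flask | substrate | partner | initiator | temperature | remark | time |
|---|---|---|---|---|---|---|
| violet | 0.20 M | 0.20 M | 5 mM | 25 °C | the very flask that is asked about, followed so far |  |
| amber | 0.13 M | 0.20 M | 5 mM | 10 °C | run made earlier |  |
| flask | 0.20 M | 0.200 M | 5.0 mM | 25 °C |  | 4.0 h |

- violet (time / h: product / %): 0.250: 52.4; 0.500: 61.2; 0.833: 63.1; 1.50: 65.1; 3.00: 70.2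
- amber (time / h: product / %): 0.667: 71.4; 2.00: 82.8; 4.00: 83.6; 6.00: 85.5; 8.00: 84.9

(standard deviation of a reading: 0.5 percentage points)

- south: at 4.0 h add partner, 50.0 % of the amount charged, then wait 8.0 h
- east: change nothing and wait 8.0 h more
- south-east: at 4.0 h raise the temperature by 20 K, then wait 8.0 h
- north: at 4.0 h take out 90 % of the product then present, then wait 8.0 h

1. product, in percent of the substrate first charged, at 4.0 h
2. which option adds most product ("none" when 2 percentage points or less is all one gets) (south / east / south-east / north / none)
3. product present, with what was taken out counted in, in percent of the substrate first charged, after east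
4. product present, with what was taken out counted in, in percent of the substrate first charged, after south-east

- removed product is counted in
- additions bring no volume worth counting

Both set the early burst aside and argue from the creep after it. The one who made the forecast says “After the burst, a slow uninitiated reaction remains”, takes that creep as second order in s, and on that ground gives 73 % at 4.0 h, 83 % after east, 95 % after south-east, and south-east as the choice.

The other, whose reckoning is mine, holds that the creep is first order in s, so the violet ratio over its 2.17 h yields 23.3 h as the decade time D, the time in which the common logarithm of s drops by one. Starting from a shortfall of 29.8 % at 3.00 h, D gives 73.0 % of product at 4.0 h, level with the forecast, but 87.7 % after east, 4.7 percentage points above it.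

The violet readings leave the dispute open, for at 1.50 h the first-order line passes 65.4 % and the second-order line 65.6 %, against a reading of 65.1 % with a scatter of 0.5 points. I take south-east too, since the amber run, colder and with less substrate, reads a decade time of 106 h, longer than the violet one, though that run differs in two settings and its reading carries the scatter.

    substrate + initiating radical → chain carrier (k = 40000 L mol⁻¹ s⁻¹, Ea = 32.0 kJ mol⁻¹)
    initiator → 2 initiating radical (k = 1.90 × 10⁻⁵ s⁻¹, Ea = 94.0 kJ mol⁻¹)
    2 initiating radical → ended chains A (k = 1.50 × 10⁶ L mol⁻¹ s⁻¹, Ea = 11.0 kJ mol⁻¹)
    partner + chain carrier → product + initiating radical (k = 27000 L mol⁻¹ s⁻¹, Ea = 12.0 kJ mol⁻¹)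
    substrate ⇌ dormant form (K = 29.0, k = 9.50 × 10⁻⁴ s⁻¹, Ea = 90.0 kJ mol⁻¹, ΔH = 15.0 kJ mol⁻¹)
    2 chain carrier → ended chains B (k = 1.00 × 10⁸ L mol⁻¹ s⁻¹, Ea = 16.0 kJ mol⁻¹)
    (constants at 25 °C)

The flask gives 73.5 % at 4.0 h, 88.5 % after east and 99.1 % after south-east, which adds 26 points against 15 points for east. The second-order view held up to 4.0 h, that being its region, and fell 5.5 points short after east. At 4.00 h the dormant form, the substrate's resting state, stands at 26.4 % against a shortfall of 26.5 %. Carried to 40.0 h in this flask, D gives 99.2 %, and the flask gives 99.1 %.

On the neighbour flask with 0.050 M of substrate, D with the violet line's height gives 73.0 % at 4.0 h. The computed neighbour stands at 89.7 %, 17 points higher, and D by its definition tells how fast a shortfall falls, not how large it starts.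

The numbers in the tables are calculated on assumed constants; the scatter is artificial.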